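Amounts come first, so I count each charge as a fraction of the left-handed and right-handed substrate charged together.

all flasks: left-handed substrate 10 mM; right-handed substrate 10 mM; free catalyst 1.4 mM
- oak: partner 12 mM (fed, over 20 min); protic impurity 2.8 mM; run made earlier
- birch: partner 12 mM (fed, over 20 min); protic impurity 4.4 mM; run made earlier
- ash: partner 6 mM (fed, over 20 min); protic impurity 2 mM; run made earlier
- flask: partner 12.0 mM (fed, over 20 min); protic impurity 2.00 mM; time 5.0 h

| run | time / h | left-handed product / % | right-handed product / % |
|---|---|---|---|
| oak | 0.417 | 28.2 | 22.8 |
| oak | 0.667 | 29.8 | 23.4 |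
| oak | 1.00 | 28.6 | 23.7 |
| oak | 2.00 | 28.4 | 22.8 |
| oak | 3.00 | 28.5 | 21.9 |
| oak | 5.00 | 29.1 | 23.1 |
| birch | 0.833 | 27.1 | 22.4 |
| birch | 1.50 | 28.1 | 21.6 |
| birch | 2.50 | 26.9 | 22.1 |
| birch | 3.00 | 27.0 | 21.7 |
| birch | 4.00 | 25.8 | 21.2 |
| birch | 5.00 | 27.3 | 20.8 |
| ash | 1.00 | 15.1 | 12.1 |
| ash | 2.00 | 14.5 | 12.8 |
| ash | 3.00 | 14.5 | 12.2 |
| ash | 4.00 | 14.4 | 12.3 |
| ash | 5.00 | 13.9 | 11.8 |

(each reading ± 0.5 percentage points)

- free catalyst is single-handed; left-handed substrate and right-handed substrate are mirror images of each other, charged as a racemate, each of them at the stated concentration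
- an excess is the difference of the two amounts in percent of their sum
- an excess is below zero if the other one leads

- excess of left-handed product over right-handed product in the product at 30 min
- excess of left-handed product over right-handed product in the product at 5.0 h
- part of the left-handed substrate and right-handed substrate charged together that has reacted at 5.0 h

1. From above: the flask's partner is 60.0 % and its free catalyst 7.00 %. If one partner makes one product and each catalyst holds one substrate, reacted substrate stays at or below 67.0 %.

2. From below: if each impurity takes one partner and nothing else takes any, the flask's product reaches 50.0 %.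

3. Tightening: oak's product, averaged over its readings, is 51.7 %. Its quench share, the partner missing from the product per impurity charged, reads 59.2 %. Birch reads 51.5 % and ash 32.8 %. The share moves with the charges, so I carry it between like flasks, and I take oak's for this flask, which has oak's partner.

4. I then reckon the flask's product at 54.1 %. Substrate held on the catalyst can add up to 7.00 %, so I place reacted substrate between 54.1 % and 61.1 %, and I commit to the middle, 57.6 %.

5. Oak's product sum reads 51.0 % at 0.417 h and 52.2 % at 5.00 h, which is flat within scatter. So I expect both excesses to equal oak's, 11.2 %.

The forecast, on the ground that “everything is over once the feed ends”, gives 11.5 %, 11.5 % and 54 %, the last at the low edge of my bracket.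

The flask gives 10.9 %, 10.9 % and 57.7 %.

    free catalyst → spent catalyst (k = 7.48 × 10⁻⁷ /s)
    partner + catalyst intermediate B → free catalyst + right-handed product (k = 4.49 /M/s)
    2 partner → self-condensation product (k = 0.0337 /M/s)
    partner + protic impurity → quenched reagent (k = 0.490 /M/s)
    partner + catalyst intermediate A → free catalyst + left-handed product (k = 14.2 /M/s)
    free catalyst + right-handed substrate ⇌ catalyst intermediate B (K = 230 /M, k = 4.96 /M/s)
    free catalyst + left-handed substrate ⇌ catalyst intermediate A (K = 78.0 /M, k = 113 /M/s)

In the flask, partner, the limiting reagent, ends at 0 %, and the quench share worked out from its products is 62.7 %, against the 59.2 % read from oak. The neighbouring flask with partner at 7.2 mM lies nearer ash in partner and has ash's impurity, so I take ash's share 32.8 %: products 32.7 %, and reacted substrate up to 39.7 %. That flask gives 36.7 % reacted, with products at 32.1 % and catalyst intermediates A and B holding 4.62 %.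

(The runs are simulated with constants of no real substance; scatter was added.)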